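**Assumptions**
- The target is (2R,3′E,7′E)-β-tocotrienol, the natural 2R series. I read the SMILES as 5,8-dimethylchroman-6-ol with a 4,8,12-trimethyltrideca-3,7,11-trienyl chain at C2, and the stereocentre works out as R (priorities O > C3 ring > C1′ chain > CH3).
- Commercial geranyllinalool is taken as the (6E,10E) isomer. It is racemic at C3, which does not matter because that carbon is destroyed in step 1.
- The route does not control C2 by asymmetric catalysis. It makes the racemate in one step and sets the configuration by physical resolution.

**Retrosynthesis**
1. The target (4) comes from enantiomer resolution of (±)-β-tocotrienol (3). The C2 quaternary centre is set only by this resolution.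
2. Compound 3 disconnects to 2,5-dimethylhydroquinone (1) and geranyllinalool (2) by a one-pot Friedel–Crafts allylation, then 6-endo oxa-cyclisation.
3. The only ring formed is the chroman, and it is formed in step 1.
4. The two free ring positions of 1 are equivalent, so only the 5,8-dimethyl regioisomer can form. The two side-chain E-alkenes are already present in 2.

**Step 1**
Reactants: 1 (2,5-dimethylbenzene-1,4-diol, 1.0 equiv) and 2 ((6E,10E)-geranyllinalool, 1.1 equiv)
Product: 3, (±)-β-tocotrienol, i.e. 2,5,8-trimethyl-2-[(3E,7E)-4,8,12-trimethyltrideca-3,7,11-trien-1-yl]chroman-6-ol (racemic at C2)
Conditions: ZnCl2 (0.5 equiv), cat. HCl, EtOAc, 50 °C, 6 h, Ar, dark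
Reagents that add atoms: none. ZnCl2 and HCl are catalysts, and water is lost.
Why: The Lewis/Brønsted acid ionises tertiary allylic alcohol 2 to an allyl cation, which alkylates a free ring position of 1 at the unhindered CH2 terminus (Friedel–Crafts allylation). The ortho phenol then adds to the adjacent trisubstituted alkene by 6-endo Markovnikov hydroalkoxylation to form the chroman. C2 arises from a planar tertiary cation, so it is racemic, and the distal E-alkenes survive because the intramolecular phenol capture is faster than attack on them.

**Step 2**
Reactants: 3 ((±)-β-tocotrienol)
Product: 4, (2R,3′E,7′E)-β-tocotrienol (target), with the 2S enantiomer discarded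
Conditions: preparative chiral-stationary-phase HPLC (Chiralcel OD-H, n-hexane/i-PrOH 99:1, 25 °C, N2, with solvent degassed and light excluded). Collect the 2R fraction, assigned by co-injection with authentic natural (R)-β-tocotrienol and by optical rotation.
Reagents that add atoms: none
Why: Enantiomer resolution on a chiral stationary phase separates the two C2 enantiomers, which differ only at the remote quaternary ether carbon. The centre is not touched chemically, so there is no scrambling.

**Compound list**

| No. | Name | SMILES | Role |
|---|---|---|---|
| 1 | 2,5-dimethylbenzene-1,4-diol (2,5-dimethylhydroquinone) | Cc1cc(O)c(C)cc1O | starting material |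
| 2 | (6E,10E)-geranyllinalool, 3,7,11,15-tetramethylhexadeca-1,6,10,14-tetraen-3-ol | C=CC(C)(O)CC/C=C(C)/CC/C=C(C)/CCC=C(C)C | starting material |
| 3 | (±)-β-tocotrienol | CC(C)=CCC/C(C)=C/CC/C(C)=C/CCC1(C)CCc2c(C)c(O)cc(C)c2O1 | intermediate |
| 4 | (2R,3′E,7′E)-β-tocotrienol | CC(C)=CCC/C(C)=C/CC/C(C)=C/CC[C@]1(C)CCc2c(C)c(O)cc(C)c2O1 | target |

**Total steps:** 2
**Longest linear sequence:** 2
The maximum yield of 4 is 50% of 3, and the actual overall yield will be lower.

**Three steps most likely to fail**
The route has only two steps, so the third entry is a sub-issue of step 1.

1. **Step 1 (condensation).** The cation may trigger polyene cyclisation or bis-alkylation, and yields of this reaction are typically modest.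
   - Fallback: change the approach to a stepwise build. Alkylate 1 with all-E geranylgeraniol by a boron-mediated ortho-allylation to give the aryl-geranylgeranyl hydroquinone, then cyclise it under a mild confined chiral Brønsted acid. This may also give enantioinduction.
2. **Step 2 (resolution).** The two enantiomers differ only at a remote centre, so separation may be poor, and the free hydroquinone monoether can oxidise on the column.
   - Fallback: abandon resolution and build C2 asymmetrically. Use a Pd-catalysed asymmetric allylic etherification of 1 with isoprene monoepoxide to make the quaternary aryl ether, close the ring by 6-endo Heck, and attach the side chain by cross-coupling.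
3. **Quality of the geranyllinalool feeding step 1.** Commercial 2 can contain 6Z or 10Z isomers, which give inseparable Z-tocotrienol contaminants.
   - Fallback: make 2 from (E,E)-farnesylacetone, whose E,E purity is checked first, by vinylmagnesium bromide addition. Alternatively, enrich the (E,E) isomer by AgNO3-silica chromatography before step 1.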